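## Retrosynthetic overview

1. Target 18 ← bromine addition to the exocyclic alkene of 17 ← SN2 chlorination of allylic alcohol 16 ← epoxide 15 ← cyclohexene 14.
2. 14 ← enol triflate reduction ← Wittig chloromethylenation of aldehyde 11 (the silyl enol ether holds the C3=C4 position).
3. The only ring is formed in one Diels–Alder reaction of 2-silyloxy diene 8 with (Z)-β-chloro enone 6; the silyloxy group fixes the regiochemistry and the (Z)-alkene fixes Cl cis to the acyl group.
4. Absolute configuration comes from the lactate carbinol in 6 (hydrogen-bonded α'-hydroxy enone); after the cycloaddition it is cut off as acetaldehyde, while the lactate carboxyl carbon stays as the vinylic CH.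
5. 6 ← O-TBS lactaldehyde 1 by ethynylation, anti-carbomagnesiation/chlorination and allylic oxidation.

Assumption: aldehyde 1 is bought as such (it is the commercial TBS-protected, DIBAL-reduced derivative of ethyl lactate); making it would add two routine steps.

## Route

Step 1
Reactants: 1 2-[(tert-butyldimethylsilyl)oxy]propanal
Product: 2 4-[(tert-butyldimethylsilyl)oxy]pent-1-yn-3-ol (C-3 epimers)
Conditions: HC≡CMgBr, THF, −78 → 0 °C; aq. NH4Cl
Reagents that add atoms: ethynylmagnesium bromide, C#C[Mg]Br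
Why: Grignard 1,2-addition of the acetylide to the aldehyde; the new carbinol forms as an epimer mixture, which does not matter because it becomes the ketone in step 3, and the bought lactate centre is untouched.

Step 2
Reactants: 2 4-[(tert-butyldimethylsilyl)oxy]pent-1-yn-3-ol
Product: 5 (4Z)-5-chloro-4-methylpent-4-ene-2,3-diol (C-3 epimers), via alkenylmagnesium chelate 3 (not isolated), via silyl-protected chloroallylic alcohol 4 (not isolated)
Conditions: MeMgBr (4 equiv), CuI (10 mol%), Et2O, 0 °C → reflux; NCS, −30 → 0 °C; then 1 M HCl/MeOH, rt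
Reagents that add atoms: methylmagnesium bromide, C[Mg]Br; N-chlorosuccinimide, O=C1CCC(=O)N1Cl
Why: Copper-catalysed anti-carbomagnesiation of the propargylic alkoxide (Duboudin reaction) puts methyl on the inner alkyne carbon and magnesium on the terminal carbon cis to the carbinol in a five-membered chelate; chlorination of the C–Mg bond with retention fixes the (Z)-chloroalkene, and acidic methanol then removes the silyl group.

Step 3
Reactants: 5 (4Z)-5-chloro-4-methylpent-4-ene-2,3-diol
Product: 6 (1Z)-1-chloro-4-hydroxy-2-methylpent-1-en-3-one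
Conditions: activated MnO2, CH2Cl2, rt
Reagents that add atoms: none
Why: Manganese dioxide oxidises only the allylic hydroxyl, leaving the saturated lactate carbinol, its configuration and the (Z)-chloroalkene untouched; the product is an intramolecularly hydrogen-bonded α'-hydroxy enone.

Step 4
Reactants: 7 3-methylbut-3-en-2-one
Product: 8 2-methyl-3-{[tri(propan-2-yl)silyl]oxy}buta-1,3-diene
Conditions: TIPSOTf, Et3N, CH2Cl2, 0 °C
Reagents that add atoms: triisopropylsilyl trifluoromethanesulfonate, CC(C)[Si](C(C)C)(C(C)C)OS(=O)(=O)C(F)(F)F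
Why: Soft enolisation; the ketone has a single enolisable position, so the cross-conjugated 2-silyloxy diene forms as one regioisomer.

Step 5
Reactants: 6 (1Z)-1-chloro-4-hydroxy-2-methylpent-1-en-3-one, 8 2-methyl-3-{[tri(propan-2-yl)silyl]oxy}buta-1,3-diene
Product: 9 1-[(1S,6S)-6-chloro-1,3-dimethyl-4-{[tri(propan-2-yl)silyl]oxy}cyclohex-3-en-1-yl]-2-hydroxypropan-1-one
Conditions: toluene, BHT (cat.), 70 °C, sealed tube; chromatography
Reagents that add atoms: none
Why: Normal-demand Diels–Alder reaction in which the silyloxy carbon ends para to the acyl-bearing carbon, the (Z)-dienophile places Cl cis to the acyl group, and the diene adds to the hydrogen-bonded s-cis enone on the face opposite the methyl of the carbinol (Masamune-type control), so the appropriate lactate enantiomer sets both ring centres as (1S,6S); the minor facial diastereomer is removed by chromatography.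

Step 6
Reactants: 9 1-[(1S,6S)-6-chloro-1,3-dimethyl-4-{[tri(propan-2-yl)silyl]oxy}cyclohex-3-en-1-yl]-2-hydroxypropan-1-one
Product: 11 (1S,6S)-6-chloro-1,3-dimethyl-4-{[tri(propan-2-yl)silyl]oxy}cyclohex-3-ene-1-carbaldehyde, via diol 10 (not isolated)
Conditions: NaBH4, MeOH, 0 °C; then NaIO4, THF/pH 7 buffer, rt
Reagents that add atoms: none
Why: Hydride reduction of the α-hydroxy ketone to the 1,2-diol followed by Malaprade glycol cleavage removes the lactate carbinol as acetaldehyde and leaves the neopentyl aldehyde; C1 is quaternary and cannot epimerise, and the silyl enol ether survives the neutral conditions.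

Step 7
Reactants: 11 (1S,6S)-6-chloro-1,3-dimethyl-4-{[tri(propan-2-yl)silyl]oxy}cyclohex-3-ene-1-carbaldehyde
Product: 12 {[(4S,5S)-5-chloro-4-[(Z)-2-chloroethenyl]-2,4-dimethylcyclohex-1-en-1-yl]oxy}tri(propan-2-yl)silane
Conditions: Ph3P+CH2Cl Cl−, NaHMDS, THF, −78 → 0 °C; chromatography
Reagents that add atoms: (chloromethyl)triphenylphosphonium chloride, ClC[P+](c1ccccc1)(c1ccccc1)c1ccccc1.[Cl-]
Why: Wittig chloromethylenation with the non-stabilised chloro ylide under salt-free kinetic conditions favours the (Z)-chloroalkene, and the E isomer is removed by chromatography; no stereocentre is touched.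

Step 8
Reactants: 12 {[(4S,5S)-5-chloro-4-[(Z)-2-chloroethenyl]-2,4-dimethylcyclohex-1-en-1-yl]oxy}tri(propan-2-yl)silane
Product: 13 (4S,5S)-5-chloro-4-[(Z)-2-chloroethenyl]-2,4-dimethylcyclohex-1-en-1-yl trifluoromethanesulfonate
Conditions: CsF, PhNTf2, DME, rt
Reagents that add atoms: N-phenylbis(trifluoromethanesulfonimide), FC(F)(F)S(=O)(=O)N(c1ccccc1)S(=O)(=O)C(F)(F)F
Why: Fluoride cleaves the silyl enol ether to the regiodefined enolate, which is O-triflated, so the tetrasubstituted enol triflate keeps the C3=C4 double bond; no stereocentre is affected.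

Step 9
Reactants: 13 (4S,5S)-5-chloro-4-[(Z)-2-chloroethenyl]-2,4-dimethylcyclohex-1-en-1-yl trifluoromethanesulfonate
Product: 14 (4S,5S)-4-chloro-5-[(Z)-2-chloroethenyl]-1,5-dimethylcyclohex-1-ene
Conditions: Pd(OAc)2 (5 mol%), PPh3, HCO2H, n-Bu3N, DMF, 60 °C
Reagents that add atoms: none
Why: Palladium-catalysed formate hydrogenolysis of the alkenyl triflate replaces OTf by H with the double bond fixed; vinyl and alkyl chlorides do not undergo oxidative addition with Pd/PPh3 at this temperature.

Step 10
Reactants: 14 (4S,5S)-4-chloro-5-[(Z)-2-chloroethenyl]-1,5-dimethylcyclohex-1-ene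
Product: 15 (1R,3S,4S,6S)-4-chloro-3-[(Z)-2-chloroethenyl]-1,3-dimethyl-7-oxabicyclo[4.1.0]heptane
Conditions: mCPBA, NaHCO3, CH2Cl2, 0 °C
Reagents that add atoms: meta-chloroperoxybenzoic acid, OOC(=O)c1cccc(Cl)c1
Why: Prilezhaev epoxidation of the only electron-rich alkene; chair-like axial attack from the face opposite the pseudo-axial chlorovinyl group and the ring chlorine (syn attack would build a syn-diaxial C–O/C–Cl contact) gives the epoxide with oxygen trans to C–Cl.

Step 11
Reactants: 15 (1R,3S,4S,6S)-4-chloro-3-[(Z)-2-chloroethenyl]-1,3-dimethyl-7-oxabicyclo[4.1.0]heptane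
Product: 16 (1S,4S,5S)-5-chloro-4-[(Z)-2-chloroethenyl]-4-methyl-2-methylidenecyclohexan-1-ol
Conditions: Et2Al(TMP) (from Et2AlCl + LiTMP), toluene, 0 °C
Reagents that add atoms: none
Why: Aluminium-amide (Yamamoto) isomerisation of an epoxide to an allylic alcohol; syn β-elimination through a cyclic transition state takes the least hindered hydrogen, that of the methyl group, so the exocyclic methylene forms and the carbinol keeps the epoxide configuration.

Step 12
Reactants: 16 (1S,4S,5S)-5-chloro-4-[(Z)-2-chloroethenyl]-4-methyl-2-methylidenecyclohexan-1-ol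
Product: 17 (1S,2S,5R)-1,5-dichloro-2-[(Z)-2-chloroethenyl]-2-methyl-4-methylidenecyclohexane
Conditions: PPh3, Cl3CC(O)CCl3, CH2Cl2, −20 → 0 °C
Reagents that add atoms: hexachloroacetone, ClC(Cl)(Cl)C(=O)C(Cl)(Cl)Cl
Why: Appel-type chlorination by SN2 attack of chloride on the alkoxyphosphonium ion, with inversion and without allylic transposition, so chlorine enters equatorially and cis to the other ring chlorine.

Step 13
Reactants: 17 (1S,2S,5R)-1,5-dichloro-2-[(Z)-2-chloroethenyl]-2-methyl-4-methylidenecyclohexane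
Product: 18 (1S,2R,4S,5S)-1-bromo-1-(bromomethyl)-2,4-dichloro-5-[(Z)-2-chloroethenyl]-5-methylcyclohexane
Conditions: Br2, CH2Cl2, −78 °C, dark
Reagents that add atoms: bromine, BrBr
Why: Electrophilic bromination of the 1,1-disubstituted alkene (the chloroalkene is deactivated); bromide opens the bromonium ion at the tertiary carbon by axial attack anti to bromine, which places the tertiary bromine axial and cis to the neighbouring chlorine and the bromomethyl group equatorial.

## Compound list

1 | 2-[(tert-butyldimethylsilyl)oxy]propanal (one enantiomer; lactate stereochemistry not shown in 1–6, 9, 10 or F1) | CC(O[Si](C)(C)C(C)(C)C)C=O | starting material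
2 | 4-[(tert-butyldimethylsilyl)oxy]pent-1-yn-3-ol (C-3 epimers) | C#CC(O)C(C)O[Si](C)(C)C(C)(C)C | intermediate
3 | cyclic (Z)-alkenylmagnesium alkoxide from carbomagnesiation of 2 (not isolated) | CC(O[Si](C)(C)C(C)(C)C)C1O[Mg]C=C1C | intermediate
4 | (1Z)-4-[(tert-butyldimethylsilyl)oxy]-1-chloro-2-methylpent-1-en-3-ol (C-3 epimers, not isolated) | Cl/C=C(/C)C(O)C(C)O[Si](C)(C)C(C)(C)C | intermediate
5 | (4Z)-5-chloro-4-methylpent-4-ene-2,3-diol (C-3 epimers) | Cl/C=C(/C)C(O)C(C)O | intermediate
6 | (1Z)-1-chloro-4-hydroxy-2-methylpent-1-en-3-one | Cl/C=C(/C)C(=O)C(C)O | intermediate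
7 | 3-methylbut-3-en-2-one | CC(=O)C(C)=C | starting material
8 | 2-methyl-3-{[tri(propan-2-yl)silyl]oxy}buta-1,3-diene | C=C(C)C(=C)O[Si](C(C)C)(C(C)C)C(C)C | intermediate
9 | 1-[(1S,6S)-6-chloro-1,3-dimethyl-4-{[tri(propan-2-yl)silyl]oxy}cyclohex-3-en-1-yl]-2-hydroxypropan-1-one | C[C@@]1(C(=O)C(C)O)CC(C)=C(O[Si](C(C)C)(C(C)C)C(C)C)C[C@@H]1Cl | intermediate
10 | 1-[(1S,6S)-6-chloro-1,3-dimethyl-4-{[tri(propan-2-yl)silyl]oxy}cyclohex-3-en-1-yl]propane-1,2-diol (C-1 epimers, not isolated) | C[C@@]1(C(O)C(C)O)CC(C)=C(O[Si](C(C)C)(C(C)C)C(C)C)C[C@@H]1Cl | intermediate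
11 | (1S,6S)-6-chloro-1,3-dimethyl-4-{[tri(propan-2-yl)silyl]oxy}cyclohex-3-ene-1-carbaldehyde | C[C@@]1(C=O)CC(C)=C(O[Si](C(C)C)(C(C)C)C(C)C)C[C@@H]1Cl | intermediate
12 | {[(4S,5S)-5-chloro-4-[(Z)-2-chloroethenyl]-2,4-dimethylcyclohex-1-en-1-yl]oxy}tri(propan-2-yl)silane | C[C@@]1(/C=C\Cl)CC(C)=C(O[Si](C(C)C)(C(C)C)C(C)C)C[C@@H]1Cl | intermediate
13 | (4S,5S)-5-chloro-4-[(Z)-2-chloroethenyl]-2,4-dimethylcyclohex-1-en-1-yl trifluoromethanesulfonate | C[C@@]1(/C=C\Cl)CC(C)=C(OS(=O)(=O)C(F)(F)F)C[C@@H]1Cl | intermediate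
14 | (4S,5S)-4-chloro-5-[(Z)-2-chloroethenyl]-1,5-dimethylcyclohex-1-ene | C[C@@]1(/C=C\Cl)CC(C)=CC[C@@H]1Cl | intermediate
15 | (1R,3S,4S,6S)-4-chloro-3-[(Z)-2-chloroethenyl]-1,3-dimethyl-7-oxabicyclo[4.1.0]heptane | C[C@@]1(/C=C\Cl)C[C@@]2(C)O[C@H]2C[C@@H]1Cl | intermediate
16 | (1S,4S,5S)-5-chloro-4-[(Z)-2-chloroethenyl]-4-methyl-2-methylidenecyclohexan-1-ol | C[C@@]1(/C=C\Cl)CC(=C)[C@@H](O)C[C@@H]1Cl | intermediate
17 | (1S,2S,5R)-1,5-dichloro-2-[(Z)-2-chloroethenyl]-2-methyl-4-methylidenecyclohexane | C[C@@]1(/C=C\Cl)CC(=C)[C@H](Cl)C[C@@H]1Cl | intermediate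
18 | (1S,2R,4S,5S)-1-bromo-1-(bromomethyl)-2,4-dichloro-5-[(Z)-2-chloroethenyl]-5-methylcyclohexane | C[C@@]1(/C=C\Cl)C[C@@](Br)(CBr)[C@H](Cl)C[C@@H]1Cl | target

## Step count and weak points

Total: 13 steps. Longest linear sequence: 12 steps (1–3 and 5–13); step 4 makes the diene.

**Step 5 (Diels–Alder).** The dienophile is trisubstituted and hindered, diene 8 is sensitive to protic and acidic partners, and only a methyl group shields one face, so rate and facial ratio may be modest. Fallback, from 6 (of the required handedness) and back at 14: use plain isoprene as the diene (neat, sealed tube, about 90 °C). No silyl enol ether is involved, but the regiochemistry is no longer enforced and the wanted adduct is expected to be the minor regioisomer. It is 1-[(1S,6S)-6-chloro-1,3-dimethylcyclohex-3-en-1-yl]-2-hydroxypropan-1-one F1 and must be separated from its 1,4-dimethyl regioisomer. The same borohydride/periodate sequence gives (1S,6S)-6-chloro-1,3-dimethylcyclohex-3-ene-1-carbaldehyde F2, and the chloromethylenation of step 7 then gives 14 directly, so steps 8 and 9 drop out.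

**Step 7 (Wittig).** The Z/E ratio of chloromethylenation on a neopentyl aldehyde is often only moderate. Fallback, from 11 and back at 12: Ohira–Bestmann homologation gives the alkyne {[(4S,5S)-5-chloro-4-ethynyl-2,4-dimethylcyclohex-1-en-1-yl]oxy}tri(propan-2-yl)silane F3. Deprotonation (LiHMDS) and NCS give {[(4S,5S)-5-chloro-4-(chloroethynyl)-2,4-dimethylcyclohex-1-en-1-yl]oxy}tri(propan-2-yl)silane F4. Syn hydroboration with dicyclohexylborane followed by protonolysis with acetic acid then gives the (Z)-chloroalkene 12 stereospecifically.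

**Step 13 (bromination).** Axial attack of bromide at C1 of the ring is hindered by the syn-axial chlorovinyl group, so some of the epimer with equatorial bromine may form. Fallback, from 17 and back at 18: accept the kinetic mixture containing (1R,2R,4S,5S)-1-bromo-1-(bromomethyl)-2,4-dichloro-5-[(Z)-2-chloroethenyl]-5-methylcyclohexane F5 and equilibrate it (LiBr, MeCN, 50 °C). Vicinal dibromides epimerise through the bromonium ion, and 18, with the bromomethyl group equatorial, should be the more stable isomer.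

## Further compounds

F1 | step 5 | 1-[(1S,6S)-6-chloro-1,3-dimethylcyclohex-3-en-1-yl]-2-hydroxypropan-1-one | C[C@@]1(C(=O)C(C)O)CC(C)=CC[C@@H]1Cl
F2 | step 5 | (1S,6S)-6-chloro-1,3-dimethylcyclohex-3-ene-1-carbaldehyde | C[C@@]1(C=O)CC(C)=CC[C@@H]1Cl
F3 | step 7 | {[(4S,5S)-5-chloro-4-ethynyl-2,4-dimethylcyclohex-1-en-1-yl]oxy}tri(propan-2-yl)silane | C[C@@]1(C#C)CC(C)=C(O[Si](C(C)C)(C(C)C)C(C)C)C[C@@H]1Cl
F4 | step 7 | {[(4S,5S)-5-chloro-4-(chloroethynyl)-2,4-dimethylcyclohex-1-en-1-yl]oxy}tri(propan-2-yl)silane | C[C@@]1(C#CCl)CC(C)=C(O[Si](C(C)C)(C(C)C)C(C)C)C[C@@H]1Cl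
F5 | step 13 | (1R,2R,4S,5S)-1-bromo-1-(bromomethyl)-2,4-dichloro-5-[(Z)-2-chloroethenyl]-5-methylcyclohexane | C[C@@]1(/C=C\Cl)C[C@](Br)(CBr)[C@H](Cl)C[C@@H]1Cl
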